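## The problem

Compound 24 is a dearomatised acylphloroglucinol. Ring A is a cyclohexadienone with a ketone at C4, a quaternary C5 carrying two prenyl groups, an enolic hydroxyl at C6 and a 3-methylbutanoyl group at C7 (benzofuran numbering); it is fused along C3a–C7a to a 2,3-dihydrofuran, ring B, made up of O1, C2 and C3. The only stereocentre is C2 (R), which bears a 2-hydroxypropan-2-yl group; C5 has two identical chains and is not stereogenic, so no centre can direct another and C2 has to be set by an external chiral agent. Three questions of position arise: O1 must be the phloroglucinol oxygen on the carbon next to the acyl-bearing C7, not the one on the far side of C3a, which ends as the C4 carbonyl; both prenyl groups must go to C5 on carbon, not to oxygen and not to the ring-fusion carbon C3a; and later steps must leave C2 untouched. The prenyl alkenes will not survive hydrogenation, strong acid or electrophilic oxidants, the tertiary alcohol ionises and dehydrates in acid, and the enolised tricarbonyl array is acidic, chelating and open to nucleophiles, so the dearomatised ring with its alkenes should appear only at the end. Until then ring A can be handled as its aromatic tautomer, a phloroglucinol in which all three oxygens and the acyl group are in place from cheap material. The feature that allows a short route is the C3–C2–O1 fragment: C3 is a methylene on C3a, ortho to the oxygen-bearing C7a, which is the exocyclic carbon of an ortho-quinone methide, and C2 is one carbon bonded to O1 and C3 whose C(CH3)2OH group is an ester once two methyl nucleophiles are taken away. C2 can therefore enter as the carbon of an ester-stabilised ylide that bonds first to C3 and then to O1, and a chiral leaving group on that ylide gives a handle on its configuration.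

## Retrosynthesis

**24 ⇒ 21 + 22.** The two C5–CH2 bonds to the prenyl groups are cut last, by way of monoprenyl phenol 23. This keeps the alkenes out of the hydrogenolysis and Grignard steps and replaces a labile dienone by the flat aromatic diol 21, whose only free ring carbon is C5. Building the quaternary carbon into a ring made from acyclic pieces would cost a whole ring synthesis. The forward reaction must alkylate carbon twice at C5 in preference to oxygen.

**21 ⇒ 20 ⇒ 18.** The benzyl–oxygen bond and the two C–CH3 bonds of the carbinol are cut, the latter through methyl ketone 19. The ester of 18 is both the group that stabilises the ylide in the key step and the precursor of the tertiary alcohol, so no extra carbon–carbon step is spent on the side chain. The forward Grignard reaction must spare the aryl ketone, which is the reason the C6 hydroxyl is left free: as a magnesium phenoxide it deactivates that ketone.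

**18 ⇒ 8 + 13.** Both bonds to C2 are cut, C3–C2 and O1–C2, in a [4+1] sense, passing through methiodide 14, ylide 15, quinone methide 16 and betaine 17.
- Against the neighbouring cuts: breaking O1–C2 alone leads back to a chiral prenyl epoxide and asks for selective mono-prenylation and oxidation of an electron-rich phenol. Breaking C3a–C3 asks for metal-mediated functionalisation of the arene.
- Here C3 comes from the most dependable reaction of an electron-rich phenol, aminomethylation, and C2 arrives with its oxygen bond and its configuration in one operation.
- The simplification is from a chiral bicycle to an achiral arene and a two-carbon ammonium salt.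
- The forward step must differentiate the faces of the ylide carbon and close onto the correct oxygen; the benzyl ether settles the second point.

**13 ⇒ 11 + 12, 11 ⇒ 9.** The N–CH2 bond of the salt is cut to O-methylquinidine or O-methylquinine 11 and methyl bromoacetate 12, and the methyl ether of 11 to the parent alkaloid 9 through alkoxide 10. The ether removes a hydroxyl that could transesterify with the neighbouring ester under carbonate. Both steps are routine.

**8 ⇒ 5 + 6, 5 ⇒ 3 + 4, 3 ⇒ 1 + 2.** The C3a–C3 bond is cut to benzyl ether 5 and iminium salt 6 (through hydroiodide 7), the benzyl ether to triol ketone 3 and benzyl bromide 4, and the aryl–acyl bond to phloroglucinol 1 and acid chloride 2. The benzyl group does two jobs: it blocks the oxygen that must become the C4 carbonyl from closing ring B, and it leaves 5 with a mirror plane so that the Mannich reaction has only one possible site.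

## Roads not taken

**Alternative 1:** Ring A, not ring B, is taken apart.
- Forward key step: heating 3-ethoxy-4,4-diprenylcyclobutenone A1 with the chiral siloxyalkyne A2 opens A1 to a vinylketene, which adds the alkyne by [2+2], reopens to a dienylketene and closes by 6π electrocyclisation. The product is dienone A3, with the gem-diprenyl carbon already in place and the future C2 carried as an acetonide-protected diol.
- Merits: it avoids the dearomatising double prenylation, the least predictable step of the chosen plan, and it takes C2 from an enantiopure diol, so enantiopurity is not in question. On both counts it is better than the chosen plan.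
- Weak points: A3 has neither ring B nor the C7 acyl group. After it the diol must be freed and closed onto C7a and not onto C4 (both carbonyl carbons flank C3a, so the regiochemical question returns at the end), the ethyl enol ether hydrolysed, and C7 acylated on a vinylogous acid. A1 and A2 each need several steps, and a vinylketene heated next to two prenyl groups may undergo intramolecular ene or [2+2] reactions.
- Comparison: the chosen plan sets against it nine steps from phloroglucinol, with the acyl group and all oxygens present from step 1 and the regiochemistry of ring B fixed by a protecting group.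

**Alternative 2:** The C3a–C3 and C7a–O1 bonds are cut.
- Forward key step: Pd(OAc)2, a phosphine and norbornene couple aryl iodide A4 with the (R)-epoxide A5; the palladacycle alkylates the ortho C–H with the epoxide CH2 and the alkoxide then closes the ring at the ipso carbon to give A6.
- Merits: the epoxide C–O bond at the stereocentre is never broken, so the configuration of A5 is carried over unchanged. This is clearly better than the chosen plan on enantiocontrol. The tertiary alcohol arrives protected, so no Grignard reagent meets the aryl ketone.
- Weak points: A4 is not a phloroglucinol derivative, since the C7a oxygen is made in the step, so its acyl group must be placed selectively beside the iodine on a meta-dioxygenated iodoarene. The ortho substituent is an enolisable ketone that can be α-arylated or bind palladium. Oxidative addition to so electron-rich an iodide is slow. The C–O reductive elimination involves a secondary alkoxide next to a fully substituted carbon. A5 needs its own asymmetric preparation. The acetal groups must be removed with acid beside a tertiary ether, and the late diprenylation remains.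
- Comparison: length is similar. The chosen plan offers cheaper reagents, no metal relay on an enolisable ketone and regiochemistry by symmetry; it pays for this with enantiocontrol that has yet to be proven.

**Alternative 3:** The O1–C2 bond is made by a 1,2-shift of the ring oxygen.
- Forward sequence: mono-C-prenylation of 5 gives A7; asymmetric epoxidation and 6-endo closure give the (3S)-chromanol A8; sulfonylation lets the ring oxygen displace the sulfonate with inversion to an oxiranium ion, which water opens at the tertiary carbon to give A9, identical with compound 20 of the chosen route.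
- Merits: the stereocentre comes from an epoxidation of a trisubstituted alkene, a dependable source of enantiopurity, and the inversion is stereospecific. On enantiocontrol it is as good as or better than the chosen plan.
- Weak points: it needs more steps to reach the same compound (prenylation, phenol protection against the oxidant, epoxidation, cyclisation, activation). Mono-prenylation of 5 is itself a selectivity problem. The sulfonate of A8 can eliminate to the conjugated 2H-chromene. The ring oxygen sits ortho to the acyl group and is a weakened neighbouring group. Water capture competes with proton loss to an isopropenyl compound.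
- Comparison: the chosen plan reaches 20 from 8 in two steps with no oxidant near the phenol; it has to set the unproven face selectivity of its ylide against the secure epoxidation.

Key step: step 6

Remarks on the chemistry, as assumptions:
- Compound 24 is written as the 4-keto-6-enol tautomer of the target SMILES; the enolised tricarbonyl array equilibrates among tautomers and nothing is claimed about which predominates.
- The cinchona series of salt 13, quinidine or quinine, is chosen so that the (2R) ester 18 is formed. The sense of induction for a methide without a substituent is not known.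

## Route

Step 1
Reactants: 1 phloroglucinol (benzene-1,3,5-triol); 2 isovaleryl chloride (3-methylbutanoyl chloride)
Product: 3 3-methyl-1-(2,4,6-trihydroxyphenyl)butan-1-one
Conditions: AlCl3 (4 equiv), PhNO2, 0 → 65 °C; ice, aq. HCl
Reagents that add atoms: none
Why: Friedel–Crafts C-acylation of a threefold activated ring whose three free carbons are equivalent; the first acyl group, chelated to aluminium, deactivates the ring, so monoacylation is expected.

Step 2
Reactants: 3 3-methyl-1-(2,4,6-trihydroxyphenyl)butan-1-one; 4 benzyl bromide
Product: 5 1-[4-(benzyloxy)-2,6-dihydroxyphenyl]-3-methylbutan-1-one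
Conditions: BnBr (1.0 equiv), K2CO3 (1.1 equiv), DMF, 0 °C → rt
Reagents that add atoms: none
Why: Williamson etherification; the two ortho hydroxyls are hydrogen-bonded to the ketone and are less acidic and less nucleophilic than the para hydroxyl, so one equivalent of base and halide should alkylate the para oxygen.

Step 3
Reactants: 5 1-[4-(benzyloxy)-2,6-dihydroxyphenyl]-3-methylbutan-1-one; 6 dimethylmethyleneammonium iodide (Eschenmoser's salt)
Product: 8 1-{4-(benzyloxy)-3-[(dimethylamino)methyl]-2,6-dihydroxyphenyl}-3-methylbutan-1-one, via hydroiodide salt 7 (not isolated)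
Conditions: 6 (1.0 equiv), CH2Cl2, 0 °C → rt; aq. NaHCO3; used without storage
Reagents that add atoms: none
Why: Mannich aminomethylation by a preformed iminium ion; the two free ring carbons of 5 are equivalent, so one regioisomer is possible, and without added base the product stays as the ammonium salt 7, which should hold back a second substitution.

Step 4
Reactants: 9 quinidine or quinine
Product: 11 O-methylquinidine or O-methylquinine, via sodium alkoxide 10 (not isolated)
Conditions: NaH (1.2 equiv), DMF, 0 °C → rt; MeI (1.05 equiv), 0 °C → rt
Reagents that add atoms: methyl iodide, CI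
Why: Williamson O-methylation; the alkoxide is far more nucleophilic than either nitrogen, so a near-stoichiometric charge of methyl iodide should give the ether without quaternisation, and no stereocentre is touched.

Step 5
Reactants: 11 O-methylquinidine or O-methylquinine; 12 methyl bromoacetate
Product: 13 2-[methoxy(6-methoxyquinolin-4-yl)methyl]-1-(2-methoxy-2-oxoethyl)-5-vinylquinuclidin-1-ium bromide
Conditions: THF, rt; the precipitated salt is filtered and washed
Reagents that add atoms: none
Why: Menshutkin N-alkylation at the quinuclidine nitrogen, much the more nucleophilic of the two; isolating the salt keeps free bromoacetate out of step 6, where it could O-alkylate the phenoxide or form an achiral ylide with liberated trimethylamine.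

Step 6
Reactants: 8 1-{4-(benzyloxy)-3-[(dimethylamino)methyl]-2,6-dihydroxyphenyl}-3-methylbutan-1-one; 13 2-[methoxy(6-methoxyquinolin-4-yl)methyl]-1-(2-methoxy-2-oxoethyl)-5-vinylquinuclidin-1-ium bromide (the pseudoenantiomer that delivers the (2R) ester)
Product: 18 methyl (2R)-4-(benzyloxy)-6-hydroxy-7-(3-methylbutanoyl)-2,3-dihydro-1-benzofuran-2-carboxylate, via trimethylammonium iodide 14 (not isolated), via ammonium ylide 15 (not isolated), via ortho-quinone methide 16 (not isolated), via ammonium phenoxide betaine 17 (not isolated)
Conditions: (a) MeI (1.2 equiv), MeCN, rt, then evaporation to dryness; (b) 14 in MeCN added slowly to 13 (1.5 equiv), Cs2CO3 (3.5 equiv), CH2Cl2, −20 °C → rt; aq. NH4Cl; 11 recovered by acid extraction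
Reagents that add atoms: none
Why: Methyl iodide quaternises the benzylic amine, and carbonate then expels trimethylamine from the phenoxide of 14 to give quinone methide 16 (the ortho form through the C7a oxygen and the para form through the other free oxygen give the same adduct), while the same base deprotonates 13 to the ester-stabilised ylide 15. The ylide carbon adds in a Michael sense to the unsubstituted methylene of 16 (C3–C2 bond) and restores the aromatic ring in betaine 17; the phenoxide ortho to the new chain then displaces the ammonium group in a 5-exo-tet SN2 closure with inversion (O1–C2 bond), giving ring B and releasing 11. The closest known reaction type is the [4+1] annulation of ortho-quinone methides generated in the flask with cinchona-derived ammonium ylides to trans-2,3-disubstituted dihydrobenzofurans, together with the racemic annulation of methylene quinone methides from phenolic Mannich salts with nitrogen ylides. C2, the only new stereocentre, is controlled by the chiral ammonium group, either through the face of the ylide left open in the C–C bond formation or, if the acidic C–H of 17 equilibrates, through the faster-closing diastereomeric betaine; (S) at the ammonium carbon of 17 becomes (R) at C2. Enantiocontrol with a methide that carries no substituent has not been demonstrated and is the point on which this step has to be tested. The step needs regioselectivity in the closure, and the substrate secures it: the other oxygen ortho to the chain is benzylated and the remaining free oxygen is para to it, so only the C7a oxygen can close. It also needs the ylide to outrun capture of 16 by the electron-rich ring of a second molecule, which the slow addition of 14 to excess ylide is meant to ensure.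

Step 7
Reactants: 18 methyl (2R)-4-(benzyloxy)-6-hydroxy-7-(3-methylbutanoyl)-2,3-dihydro-1-benzofuran-2-carboxylate
Product: 20 1-[(2R)-4-(benzyloxy)-6-hydroxy-2-(2-hydroxypropan-2-yl)-2,3-dihydro-1-benzofuran-7-yl]-3-methylbutan-1-one, via methyl ketone 19 (not isolated)
Conditions: MeMgBr (3.5 equiv), THF, −78 → 0 °C; aq. NH4Cl
Reagents that add atoms: methylmagnesium bromide, C[Mg]Br
Why: Twofold Grignard addition to the ester; the first equivalent turns the phenol into a magnesium phenoxide chelated to the aryl ketone, which as a doubly ortho-substituted vinylogous carboxylate is far less electrophilic than the α-aryloxy ester and its ketone successor 19. C2 is not a reacting centre, and low temperature should keep 19 from enolising, so the (2R) configuration is carried through.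

Step 8
Reactants: 20 1-[(2R)-4-(benzyloxy)-6-hydroxy-2-(2-hydroxypropan-2-yl)-2,3-dihydro-1-benzofuran-7-yl]-3-methylbutan-1-one
Product: 21 1-[(2R)-4,6-dihydroxy-2-(2-hydroxypropan-2-yl)-2,3-dihydro-1-benzofuran-7-yl]-3-methylbutan-1-one
Conditions: H2 (1 atm), 10% Pd/C (palladium metal on carbon), EtOAc, rt
Reagents that add atoms: none
Why: Hydrogenolysis of a benzyl aryl ether under neutral conditions; no alkene is yet present, the hydrogen-bonded aryl ketone is inert at one atmosphere, and the C2–O1 bond is not benzylic.

Step 9
Reactants: 21 1-[(2R)-4,6-dihydroxy-2-(2-hydroxypropan-2-yl)-2,3-dihydro-1-benzofuran-7-yl]-3-methylbutan-1-one; 22 prenyl bromide (1-bromo-3-methylbut-2-ene)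
Product: 24 (2R)-6-hydroxy-2-(2-hydroxypropan-2-yl)-7-(3-methylbutanoyl)-5,5-bis(3-methylbut-2-en-1-yl)-2,3-dihydro-1-benzofuran-4(5H)-one, via monoprenyl phenol 23 (not isolated)
Conditions: 22 (2.2 equiv), 10% aq. KOH, 0 °C → rt; aq. HCl to pH 3
Reagents that add atoms: none
Why: Base-mediated twofold C-alkylation of an acylphloroglucinol phenoxide at C5, the only unsubstituted ring carbon and ortho to both phenoxide oxygens; the second alkylation on the same carbon dearomatises ring A, a long-known reaction of this compound class. Water solvates the phenoxide oxygens and so favours attack through carbon; the carbinol and C2 are not involved.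

## Compound list

1 | phloroglucinol (benzene-1,3,5-triol) | Oc1cc(O)cc(O)c1 | starting material
2 | isovaleryl chloride (3-methylbutanoyl chloride) | CC(C)CC(=O)Cl | starting material
3 | 3-methyl-1-(2,4,6-trihydroxyphenyl)butan-1-one | CC(C)CC(=O)c1c(O)cc(O)cc1O | intermediate
4 | benzyl bromide | BrCc1ccccc1 | starting material
5 | 1-[4-(benzyloxy)-2,6-dihydroxyphenyl]-3-methylbutan-1-one | CC(C)CC(=O)c1c(O)cc(OCc2ccccc2)cc1O | intermediate
6 | dimethylmethyleneammonium iodide (Eschenmoser's salt) | C=[N+](C)C.[I-] | starting material
7 | [6-(benzyloxy)-2,4-dihydroxy-3-(3-methylbutanoyl)phenyl]-N,N-dimethylmethanaminium iodide (hydroiodide of 8) | CC(C)CC(=O)c1c(O)cc(OCc2ccccc2)c(C[NH+](C)C)c1O.[I-] | intermediate (not isolated)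
8 | 1-{4-(benzyloxy)-3-[(dimethylamino)methyl]-2,6-dihydroxyphenyl}-3-methylbutan-1-one | CC(C)CC(=O)c1c(O)cc(OCc2ccccc2)c(CN(C)C)c1O | intermediate
9 | quinidine or quinine, (6-methoxyquinolin-4-yl)(5-vinylquinuclidin-2-yl)methanol (one alkaloid, drawn without its configuration here and in 10, 11, 13, 15 and 17) | COc1ccc2nccc(C(O)C3CC4CCN3CC4C=C)c2c1 | starting material
10 | sodium (6-methoxyquinolin-4-yl)(5-vinylquinuclidin-2-yl)methanolate | COc1ccc2nccc(C([O-])C3CC4CCN3CC4C=C)c2c1.[Na+] | intermediate (not isolated)
11 | O-methylquinidine or O-methylquinine, 2-[methoxy(6-methoxyquinolin-4-yl)methyl]-5-vinylquinuclidine | COc1ccc2nccc(C(OC)C3CC4CCN3CC4C=C)c2c1 | intermediate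
12 | methyl bromoacetate | BrCC(=O)OC | starting material
13 | 2-[methoxy(6-methoxyquinolin-4-yl)methyl]-1-(2-methoxy-2-oxoethyl)-5-vinylquinuclidin-1-ium bromide (configuration at nitrogen fixed by the cage) | COc1ccc2nccc(C(OC)C3CC4CC[N+]3(CC(=O)OC)CC4C=C)c2c1.[Br-] | intermediate
14 | [6-(benzyloxy)-2,4-dihydroxy-3-(3-methylbutanoyl)phenyl]-N,N,N-trimethylmethanaminium iodide | CC(C)CC(=O)c1c(O)cc(OCc2ccccc2)c(C[N+](C)(C)C)c1O.[I-] | intermediate (not isolated)
15 | {2-[methoxy(6-methoxyquinolin-4-yl)methyl]-5-vinylquinuclidin-1-ium-1-yl}(methoxycarbonyl)methanide | COc1ccc2nccc(C(OC)C3CC4CC[N+]3([CH-]C(=O)OC)CC4C=C)c2c1 | intermediate (not isolated)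
16 | 3-(benzyloxy)-5-hydroxy-2-methylidene-6-(3-methylbutanoyl)cyclohexa-3,5-dien-1-one | CC(C)CC(=O)C1=C(O)C=C(OCc2ccccc2)C(=C)C1=O | intermediate (not isolated)
17 | 3-(benzyloxy)-5-hydroxy-2-[(2S)-3-methoxy-2-{2-[methoxy(6-methoxyquinolin-4-yl)methyl]-5-vinylquinuclidin-1-ium-1-yl}-3-oxopropyl]-6-(3-methylbutanoyl)phenolate | COc1ccc2nccc(C(OC)C3CC4CC[N+]3([C@H](C(=O)OC)Cc5c(OCc6ccccc6)cc(O)c(C(=O)CC(C)C)c5[O-])CC4C=C)c2c1 | intermediate (not isolated)
18 | methyl (2R)-4-(benzyloxy)-6-hydroxy-7-(3-methylbutanoyl)-2,3-dihydro-1-benzofuran-2-carboxylate | CC(C)CC(=O)c1c(O)cc(OCc2ccccc2)c2c1O[C@@H](C(=O)OC)C2 | intermediate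
19 | 1-[(2R)-2-acetyl-4-(benzyloxy)-6-hydroxy-2,3-dihydro-1-benzofuran-7-yl]-3-methylbutan-1-one | CC(C)CC(=O)c1c(O)cc(OCc2ccccc2)c2c1O[C@@H](C(C)=O)C2 | intermediate (not isolated)
20 | 1-[(2R)-4-(benzyloxy)-6-hydroxy-2-(2-hydroxypropan-2-yl)-2,3-dihydro-1-benzofuran-7-yl]-3-methylbutan-1-one | CC(C)CC(=O)c1c(O)cc(OCc2ccccc2)c2c1O[C@@H](C(C)(C)O)C2 | intermediate
21 | 1-[(2R)-4,6-dihydroxy-2-(2-hydroxypropan-2-yl)-2,3-dihydro-1-benzofuran-7-yl]-3-methylbutan-1-one | CC(C)CC(=O)c1c(O)cc(O)c2c1O[C@@H](C(C)(C)O)C2 | intermediate
22 | prenyl bromide (1-bromo-3-methylbut-2-ene) | CC(C)=CCBr | starting material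
23 | 1-[(2R)-4,6-dihydroxy-2-(2-hydroxypropan-2-yl)-5-(3-methylbut-2-en-1-yl)-2,3-dihydro-1-benzofuran-7-yl]-3-methylbutan-1-one | CC(C)CC(=O)c1c(O)c(CC=C(C)C)c(O)c2c1O[C@@H](C(C)(C)O)C2 | intermediate (not isolated)
24 | (2R)-6-hydroxy-2-(2-hydroxypropan-2-yl)-7-(3-methylbutanoyl)-5,5-bis(3-methylbut-2-en-1-yl)-2,3-dihydro-1-benzofuran-4(5H)-one | CC(C)=CCC1(CC=C(C)C)C(=O)C2=C(O[C@@H](C(C)(C)O)C2)C(C(=O)CC(C)C)=C1O | target

## Step count and risks

Total steps: 9. Longest linear sequence: 7 steps (1, 2, 3, 6, 7, 8, 9) from phloroglucinol; steps 4 and 5 form a two-step side branch that joins at step 6.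

**Step 6 (key step).**
- What may go wrong: poor facial selectivity at the ylide carbon. The methide terminus carries no substituent, so only the differentiation of the ylide's own faces by the ammonium group can set C2. Epimerisation of the betaine or of the α-aryloxy ester under carbonate would erode whatever selectivity is reached. Capture of the quinone methide by the electron-rich ring of a second molecule would lower the conversion to annulation product.
- Fallback (from 8, returning at 18): methiodide 14 is treated with the achiral salt 1-(2-methoxy-2-oxoethyl)-4-aza-1-azoniabicyclo[2.2.2]octane bromide F1, made beforehand from 12 and 1,4-diazabicyclo[2.2.2]octane, and Cs2CO3. This racemic annulation of established type should give racemic methyl 4-(benzyloxy)-6-hydroxy-7-(3-methylbutanoyl)-2,3-dihydro-1-benzofuran-2-carboxylate F2, from which the (2R) enantiomer 18 is separated by preparative chromatography on a chiral stationary phase.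

**Step 9.**
- What may go wrong: alkylation on oxygen in place of carbon, arrest after the first prenylation, or a second alkylation at the ring-fusion carbon C3a, which is also ortho and para to phenoxide oxygens. Dearomatising dialkylations of this kind are seldom clean.
- Fallback (from 21, returning at 24): the reaction is stopped after one equivalent of 22 and the monoprenyl phenol 23 is isolated. The second prenyl group is then introduced by a π-allylpalladium alkylation of Tsuji–Trost type (Pd(PPh3)4, prenyl methyl carbonate, THF), which attacks through the soft carbon of the phenoxide at the less hindered allyl terminus. No compound outside the list is made.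

**Step 7.**
- What may go wrong: over-addition of the Grignard reagent to the aryl ketone if the magnesium phenoxide does not shield it well enough, and loss of configuration by enolisation of the intermediate α-aryloxy methyl ketone 19.
- Fallback (from 18, returning at 24): the Grignard step is moved to the end. Hydrogenolysis of 18 (H2, Pd/C) gives methyl (2R)-4,6-dihydroxy-7-(3-methylbutanoyl)-2,3-dihydro-1-benzofuran-2-carboxylate F3. Twofold C-prenylation with 22 and NaOMe in MeOH at 0 °C (non-hydrolytic, to keep the methyl ester) gives methyl (2R)-6-hydroxy-7-(3-methylbutanoyl)-5,5-bis(3-methylbut-2-en-1-yl)-4-oxo-2,3,4,5-tetrahydro-1-benzofuran-2-carboxylate F4. Its tricarbonyl array is masked as the magnesium enolate by the first equivalent of MeMgBr, so the excess adds to the ester alone and gives 24. The alkoxide step carries its own risk of epimerisation at C2.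

**Step 2.**
- What may go wrong: over-alkylation to the 2,4-dibenzyl ether and C-benzylation of the very electron-rich ring, both at the expense of the mono-ether.
- Fallback (from 3, returning at 5): benzylation is driven with 2.2 equivalents of 4 to 1-[2,4-bis(benzyloxy)-6-hydroxyphenyl]-3-methylbutan-1-one F5, in which the last, chelated hydroxyl resists alkylation. The benzyl ether ortho to the carbonyl is then removed by chelation-controlled cleavage with BCl3 (1 equiv, CH2Cl2, −78 °C) to give 5.

## Further compounds

F1 | step 6 | 1-(2-methoxy-2-oxoethyl)-4-aza-1-azoniabicyclo[2.2.2]octane bromide | COC(=O)C[N+]12CCN(CC1)CC2.[Br-]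
F2 | step 6 | racemic methyl 4-(benzyloxy)-6-hydroxy-7-(3-methylbutanoyl)-2,3-dihydro-1-benzofuran-2-carboxylate | CC(C)CC(=O)c1c(O)cc(OCc2ccccc2)c2c1OC(C(=O)OC)C2
F0 | step 9 | none | none
F3 | step 7 | methyl (2R)-4,6-dihydroxy-7-(3-methylbutanoyl)-2,3-dihydro-1-benzofuran-2-carboxylate | CC(C)CC(=O)c1c(O)cc(O)c2c1O[C@@H](C(=O)OC)C2
F4 | step 7 | methyl (2R)-6-hydroxy-7-(3-methylbutanoyl)-5,5-bis(3-methylbut-2-en-1-yl)-4-oxo-2,3,4,5-tetrahydro-1-benzofuran-2-carboxylate | CC(C)=CCC1(CC=C(C)C)C(=O)C2=C(O[C@@H](C(=O)OC)C2)C(C(=O)CC(C)C)=C1O
F5 | step 2 | 1-[2,4-bis(benzyloxy)-6-hydroxyphenyl]-3-methylbutan-1-one | CC(C)CC(=O)c1c(O)cc(OCc2ccccc2)cc1OCc1ccccc1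
A1 | alternative 1 | 3-ethoxy-4,4-bis(3-methylbut-2-en-1-yl)cyclobut-2-en-1-one | CCOC1=CC(=O)C1(CC=C(C)C)CC=C(C)C
A2 | alternative 1 | triisopropyl({3-[(4R)-2,2,5,5-tetramethyl-1,3-dioxolan-4-yl]prop-1-yn-1-yl}oxy)silane | CC(C)[Si](OC#CC[C@H]1OC(C)(C)OC1(C)C)(C(C)C)C(C)C
A3 | alternative 1 | 5-ethoxy-6,6-bis(3-methylbut-2-enyl)-2-{[(4R)-2,2,5,5-tetramethyl-1,3-dioxolan-4-yl]methyl}-3-(triisopropylsilyloxy)cyclohexa-2,4-dien-1-one | CCOC1=CC(O[Si](C(C)C)(C(C)C)C(C)C)=C(C[C@H]2OC(C)(C)OC2(C)C)C(=O)C1(CC=C(C)C)CC=C(C)C
A4 | alternative 2 | 1-[2-iodo-4,6-bis(methoxymethoxy)phenyl]-3-methylbutan-1-one | CC(C)CC(=O)c1c(I)cc(OCOC)cc1OCOC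
A5 | alternative 2 | triethyl({2-[(2R)-oxiran-2-yl]propan-2-yl}oxy)silane | CC[Si](CC)(CC)OC(C)(C)[C@H]1CO1
A6 | alternative 2 | 1-[(2R)-4,6-bis(methoxymethoxy)-2-(2-triethylsilyloxypropan-2-yl)-2,3-dihydro-1-benzofuran-7-yl]-3-methylbutan-1-one | CC(C)CC(=O)c1c(OCOC)cc(OCOC)c2c1O[C@@H](C(C)(C)O[Si](CC)(CC)CC)C2
A7 | alternative 3 | 1-[4-(benzyloxy)-2,6-dihydroxy-3-(3-methylbut-2-en-1-yl)phenyl]-3-methylbutan-1-one | CC(C)CC(=O)c1c(O)cc(OCc2ccccc2)c(CC=C(C)C)c1O
A8 | alternative 3 | 1-[(3S)-5-(benzyloxy)-3,7-dihydroxy-2,2-dimethyl-3,4-dihydro-2H-1-benzopyran-8-yl]-3-methylbutan-1-one | CC(C)CC(=O)c1c(O)cc(OCc2ccccc2)c2c1OC(C)(C)[C@@H](O)C2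
A9 | alternative 3 | 1-[(2R)-4-(benzyloxy)-6-hydroxy-2-(2-hydroxypropan-2-yl)-2,3-dihydro-1-benzofuran-7-yl]-3-methylbutan-1-one | CC(C)CC(=O)c1c(O)cc(OCc2ccccc2)c2c1O[C@@H](C(C)(C)O)C2
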